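A small charge of initiator, 1 mol% on free monomer, went into this flask, less than in Wednesday's run or Saturday's.

| flask | free monomer | protic impurity | initiator | remark | time |
|---|---|---|---|---|---|
| Wednesday's | 0.50 M | 0.050 M | 1.4 mol% | run made earlier |  |
| Saturday's | 0.50 M | 0.050 M | 2.2 mol% | run made earlier |  |
| flask | 0.50 M | 0.0500 M | 1 mol% |  | 15 min |

| run | time / min | monomer in chains / % | free monomer / % |
|---|---|---|---|
| Wednesday's | 1.33 | 38.7 | 58.7 |
| Wednesday's | 2.00 | 49.5 | 43.7 |
| Wednesday's | 3.00 | 59.8 | 29.8 |
| Wednesday's | 4.00 | 64.9 | 20.3 |
| Wednesday's | 6.00 | 65.3 | 9.0 |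
| Wednesday's | 10.0 | 54.5 | 1.0 |
| Saturday's | 1.33 | 45.1 | 50.6 |
| Saturday's | 2.00 | 56.7 | 35.7 |
| Saturday's | 3.00 | 66.4 | 22.0 |
| Saturday's | 4.00 | 70.0 | 12.2 |
| Saturday's | 6.00 | 68.5 | 3.9 |
| Saturday's | 10.0 | 54.5 | 0.9 |

(standard deviation of a reading: 0.5 percentage points)

- when, up to 15 min, the flask holds most monomer in chains
- the amount of monomer in chains, in percent of the free monomer charged, at that time
- the first time at which monomer in chains reaches 19%, in the same percent, in min

- what was read earlier has a scatter of 0.5 percentage points, one standard deviation

In both earlier runs, free monomer fell first order, so I read its constant k from the first and fourth readings. The sum of free monomer and monomer in chains then fell in step with the time integral of monomer in chains, so I read a loss constant d from the fourth reading to the last.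

| run | k | d |
|---|---|---|
| Wednesday's | 0.398 min⁻¹ | 0.0803 min⁻¹ |
| Saturday's | 0.533 min⁻¹ | 0.0697 min⁻¹ |

I took the mean d, 0.0750 min⁻¹. The two k values gave an order in initiator of 0.647, and so k = 0.320 min⁻¹ for this flask, outside the tested loadings.

At the peak, k·c(free monomer) equals d·c(monomer in chains), so c(monomer in chains)/c(free monomer) must there equal k/d. With ln(k/d)/(k−d), this first pass put the peak at 5.92 min.

The weak link was that order, read from two scattered runs. If growing radicals end in pairs, the order is 0.5, which gave k = 0.336 min⁻¹. I committed to this k, and so to a crossing ratio, k over d, of 4.48. The peak then came at 5.74 min, at about 65.0% of the charge, and the level asked for at 0.627 min.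

The forecast gave 5.6 min, 63.5% and 0.66 min. Its peak stood below mine, shaved because “the model runs a little high against the data near the peak”.

The flask gave 5.73 min, 63.6% and 0.654 min.

    free monomer + growing radical → monomer in chains + growing radical, rate k1*[growing radical]*[free monomer] (k = 53000 L mol⁻¹ s⁻¹)
    2 growing radical → dead chain (k = 5.00 × 10⁷ L mol⁻¹ s⁻¹)
    initiator → 2 initiating radical (k = 0.00660 min⁻¹)
    free monomer + initiating radical → growing radical + monomer in chains (k = 2.60 × 10⁵ L mol⁻¹ s⁻¹)
    protic impurity + free monomer → quenched substrate (k = 0.260 L mol⁻¹ min⁻¹)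
    monomer in chains → over-reaction product (k = 0.0730 min⁻¹)

In this flask, monomer in chains was made 5.15 times faster than it was used up at 2.00 min, and at 15.0 min that ratio was 0.0710. Between them, at 5.73 min, the flask held 4.50 parts of monomer in chains per part of free monomer, beside a crossing ratio of 4.48. In the neighbouring reading at 4.0 min, the crossing ratio times c(free monomer)/c(monomer in chains) was 1.88, above one, and monomer in chains stood at 60.5%.

The numbers in the tables were computed for an exercise; scatter was added.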